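**Assumption:** the SMILES is read as nineteen CH2 groups between the ester oxygen and the stereocentre, i.e. the target is (S)-20-methyldocosyl 2,3-dihydroxybenzoate. Chain numbering used below: C1 = OCH2, C20 = stereocentre (S), 20-CH3 = branch, C21–C22 = ethyl.

## The problem

Gentiside B (12) is the 2,3-dihydroxybenzoate of an anteiso C23 alcohol: nineteen unbranched methylenes (C1–C19) ending in C20, which carries H, CH3, C2H5 (C21–C22) and the chain. The chain has to be joined from purchasable pieces, and any homologue or chain isomer from a faulty coupling is a wax of the same polarity as the product, so each C–C bond must be made at a defined place. C20 is the only stereocentre. It bears no heteroatom, lies nineteen methylenes from the nearest functional group, and its two larger substituents (ethyl and n-alkyl) are identical up to the β-carbon. Nothing in the molecule can therefore control it, and nothing downstream (crystallisation, resolution through the hydroxyl) can be relied on to correct it. The aromatic part is a free catechol ortho to an ester: it is oxidised to the o-quinone by air under base, its phenols compete with the carboxyl group in acylations, and the ester does not survive hydride or organometallic reagents, so it is introduced last. The feature that opens the problem is that C20 carries exactly one CH3 and one C2H5. The C20–C21 bond and one C–H bond of the 20-methyl carbon are the two bonds formed when an ethyl–metal bond adds across a terminal vinyl group (internal carbon = future C20, terminal carbon = future 20-CH3) and the carbon–metal bond is then protonated. Read this way, the stereocentre becomes a choice of enantioface of a monosubstituted alkene, where a catalyst must tell H from the whole chain rather than ethyl from alkyl, and the precursor is an achiral, unbranched ω-alkenol.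

## Retrosynthesis

**Ester, C1–O bond.** The last bond made is the alkyl–oxygen bond of the ester, by attack of the carboxylate of 2,3-dihydroxybenzoic acid 10 on activated C1 of (S)-20-methyldocosan-1-ol 9. Cutting the acyl–oxygen bond instead would require acyl activation of 10 and protection of the catechol (two extra steps). The alkyl–oxygen cut uses the gap of about seven pKa units between CO2H and the phenols. The precursors are a commercial acid and an alcohol with one stereocentre. The forward reaction must be chemoselective for carboxylate over phenol, neutral and non-oxidising.

**Key cut, C20–C21 and one C–H of 20-CH3.** Alcohol 9 is cut at the bond from C20 to the ethyl group and at one C–H bond of the 20-methyl carbon, which leads to henicos-20-en-1-ol 6 and triethylaluminium. The neighbouring cuts (C18–C19 or C19–C20) keep the stereocentre inside a purchased fragment or need a vinyl surrogate plus hydrogenation. This cut instead removes branch and stereocentre together and leaves an achiral, linear alkenol. The forward reaction must put ethyl on the internal carbon, select one face of an alkene that has no directing group, tolerate the remote hydroxyl (as aluminium alkoxide 7), and end with clean protonolysis of the alane 8.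

**Chain, C10–C11.** Alkenol 6 is cut in the middle of its unbranched run into 11-bromoundec-1-ene 1 (used as Grignard reagent 3) and 10-bromodecan-1-ol 2. This is the position at which both halves are commercial α,ω-bifunctional blocks; any other cut needs a partner that must first be made. The forward reaction is a Cu-catalysed sp3–sp3 coupling with the hydroxyl carried as magnesium alkoxide 4.

## Roads not taken

**Alternative 1:** (the most obvious) cut C18–C19 and buy the stereocentre. The Grignard reagent of (S)-1-bromo-2-methylbutane A1 would be coupled under Cu catalysis with 18-bromooctadecan-1-ol A2 to give 9, followed by esterification. Its enantiopurity is that of the chiral pool, a real advantage, and this logic is therefore kept as the fallback for step 2. Against it: A2 is not a commodity and must itself be assembled, or the chain built through a statistically mono-substituted dibromide. The stereocentre enters as a stoichiometric building block that fixes one enantiomer series and one branch size. The chosen plan reaches 9 in two steps from two commodity blocks and creates branch and configuration catalytically; the other enantiomer (antipodal catalyst) or an iso terminus (Me3Al) would come from the same alkene 6.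

**Alternative 2:** cut C19–C20 with the ethyl group disguised as vinyl. Cu-catalysed asymmetric allylic alkylation (SN2′) of (E)-1-bromobut-2-ene A3 by [18-(tert-butyldimethylsilyloxy)octadecyl]magnesium bromide A4 would give, after desilylation, (R)-20-methyldocos-21-en-1-ol A5, and hydrogenation of the vinyl group would give 9. This also sets C20 by catalysis. It needs the non-commodity C18 chain in protected form and a low-temperature addition of a poorly soluble C18 alkylmagnesium. It also needs control of SN2′ against SN2, since the linear product hydrogenates to an unbranched alcohol that is hard to separate from 9. Three extra steps follow (protection, deprotection, hydrogenation). The carboalumination reaches the same C20 from an alkene that needs no leaving group, with regiochemistry fixed by the monosubstituted alkene.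

**Alternative 3:** cut the C20–H bond. Asymmetric hydrogenation of 20-methylidenedocosan-1-ol A6, or of the trisubstituted isomer (E)-20-methyldocos-20-en-1-ol A7, would give 9. In A6 the prochiral carbon carries ethyl and an n-alkyl chain that are identical up to the β-carbon and no coordinating group is within reach, so a catalyst has almost nothing with which to tell the faces apart. A7 offers a better steric difference but must be geometrically pure, because E and Z isomers lead to opposite configurations, and that costs a longer run-up. In the chosen plan the catalyst distinguishes H from the entire chain at the alkene carbon, the largest difference the skeleton offers.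

Key step: step 2

## Route

**Step 1**
Reactants: 1 11-bromoundec-1-ene; 2 10-bromodecan-1-ol
Product: 6 henicos-20-en-1-ol, via undec-10-enylmagnesium bromide 3 (not isolated), via bromomagnesium 10-bromodecan-1-olate 4 (not isolated), via bromomagnesium henicos-20-en-1-olate 5 (not isolated)
Conditions: Mg, THF, 45 °C (1 → 3, 2.3 equiv); then 2, Li2CuCl4 (3 mol %), THF, −10 °C → rt; 1 M HCl
Reagents that add atoms: none
Why: Cu-catalysed sp3–sp3 cross-coupling of a primary alkyl Grignard reagent with a primary alkyl bromide (Li2CuCl4); the first equivalent of 3 turns the hydroxyl of 2 into the inert alkoxide 4, a further equivalent displaces the bromide to give alkoxide 5, and acid releases 6. The remote terminal alkene is a spectator and no stereocentre is formed.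

**Step 2**
Reactants: 6 henicos-20-en-1-ol
Product: 9 (S)-20-methyldocosan-1-ol, via diethylaluminium henicos-20-en-1-olate 7 (not isolated), via [(2S)-21-(diethylalumanyloxy)-2-ethylhenicosyl]diethylalumane 8 (not isolated)
Conditions: Et3Al (3 equiv), (+)-(NMI)2ZrCl2 [(+)-bis(1-neomenthylindenyl)zirconium dichloride, 5 mol %], CH2Cl2, 0 → 23 °C; then 2 M HCl, 0 °C
Reagents that add atoms: triethylaluminium, CC[Al](CC)CC (supplies C21–C22)
Why: This is the Zr-catalysed asymmetric carboalumination of a monosubstituted alkene (ZACA reaction, ethylalumination variant) followed by protonolysis of the C–Al bond, the closest known reaction type, applied without change. The first equivalent of Et3Al converts the hydroxyl into the diethylaluminium alkoxide 7 (ethane is lost), which is inert and nineteen methylenes from the alkene, so that C20=C21 behaves as a plain 1-alkene. The zirconocene is alkylated and ionised by the alane to a cationic Zr–Et species, the alkene inserts into Zr–Et by the acyclic pathway with Zr on the terminal carbon and ethyl on C20, and Zr→Al transmetalation releases the primary alane 8 and regenerates Zr–Et. No ring is closed. The only new stereocentre, C20, is set in the insertion step by the chiral bis(neomenthylindenyl) ligand frame, which selects one enantioface of the alkene; the (+)-catalyst is specified because its antipode is known to convert 1-alkenes into (R)-2-alkyl-1-alkanols after oxidation, and the oxidised and protonated products of one alane carry the same CIP descriptor, so ethyl delivery to the Re face of C20 and the S configuration are expected (the sense is to be confirmed on a model 1-alkene; both catalyst antipodes are available). Regioselectivity is secured by the monosubstituted alkene, and the chlorinated solvent with the bulky indenyl ligands suppresses β-H transfer and the cyclic aluminacyclopentane manifold, which would give the same constitution after protonolysis but lower enantioselectivity. Aqueous HCl then replaces the C–Al bond by C–H, turning the metalated carbon into the 20-methyl group without touching C20, which is never metalated or sp2 after the insertion.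

**Step 3**
Reactants: 9 (S)-20-methyldocosan-1-ol; 10 2,3-dihydroxybenzoic acid
Product: 12 gentiside B [(S)-20-methyldocosyl 2,3-dihydroxybenzoate], via (S)-(20-methyldocosyloxy)triphenylphosphonium 2,3-dihydroxybenzoate 11 (not isolated)
Conditions: 10 (1.3 equiv), PPh3 (1.3 equiv), DIAD (1.3 equiv), THF, 0 °C → rt
Reagents that add atoms: none
Why: Mitsunobu esterification: the PPh3–DIAD betaine is protonated by the carboxylic acid of 10 (pKa about 3, against about 10 for the phenols), the alcohol is activated as alkoxyphosphonium salt 11, and the carboxylate displaces Ph3P=O at the primary carbon C1. This preference for CO2H over phenolic OH is established for unprotected phenolic acids, catechols included; C20 is untouched and the conditions are neutral and non-oxidising.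

## Compound list

1 | 11-bromoundec-1-ene | C=CCCCCCCCCCBr | starting material
2 | 10-bromodecan-1-ol | OCCCCCCCCCCBr | starting material
3 | undec-10-enylmagnesium bromide | C=CCCCCCCCCC[Mg]Br | intermediate
4 | bromomagnesium 10-bromodecan-1-olate | Br[Mg]OCCCCCCCCCCBr | intermediate
5 | bromomagnesium henicos-20-en-1-olate | C=CCCCCCCCCCCCCCCCCCCCO[Mg]Br | intermediate
6 | henicos-20-en-1-ol | C=CCCCCCCCCCCCCCCCCCCCO | intermediate
7 | diethylaluminium henicos-20-en-1-olate | C=CCCCCCCCCCCCCCCCCCCCO[Al](CC)CC | intermediate
8 | [(2S)-21-(diethylalumanyloxy)-2-ethylhenicosyl]diethylalumane | CC[C@H](C[Al](CC)CC)CCCCCCCCCCCCCCCCCCCO[Al](CC)CC | intermediate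
9 | (S)-20-methyldocosan-1-ol | CC[C@H](C)CCCCCCCCCCCCCCCCCCCO | intermediate
10 | 2,3-dihydroxybenzoic acid | OC(=O)c1cccc(O)c1O | starting material
11 | (S)-(20-methyldocosyloxy)triphenylphosphonium 2,3-dihydroxybenzoate | CC[C@H](C)CCCCCCCCCCCCCCCCCCCO[P+](c1ccccc1)(c1ccccc1)c1ccccc1.[O-]C(=O)c1cccc(O)c1O | intermediate
12 | gentiside B, (S)-20-methyldocosyl 2,3-dihydroxybenzoate | CC[C@H](C)CCCCCCCCCCCCCCCCCCCOC(=O)c1cccc(O)c1O | target

## Step count and least certain steps

Total step count: 3. Longest linear sequence: 3 steps (1 + 2 → 6 → 9 → 12).

**Step 2 (key step).** The most likely failure is incomplete enantioface selection in the insertion. Precedent with triethylaluminium on simple 1-alkenes is high but short of complete, and C20 cannot be upgraded later because it is too far from the hydroxyl for crystallisation or enzymatic resolution to act on it. Second, β-hydride transfer from the ethylzirconium species (hydrometalation) can compete with carbometalation and would leave an unbranched chain two carbons shorter, which is hard to separate from 9 except by reversed-phase chromatography. Third, leakage into the cyclic carbometalation manifold would lower the selectivity, and the aluminium alkoxide may slow the catalyst. The enantiomeric purity of 9 has to be assayed at this stage.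
Fallback (sets out from 2, returns to the route at 9): the stereocentre is taken from the chiral pool. (S)-1-Bromo-2-methylbutane A1 is converted into (S)-2-methylbutylmagnesium bromide F1, which is coupled (Li2CuCl4, THF, −10 °C) with an excess of 1,8-dibromooctane F2 to give (S)-1-bromo-10-methyldodecane F3, purified by distillation. Its Grignard reagent (S)-10-methyldodecylmagnesium bromide F4 is coupled under the conditions of step 1 with alkoxide 4, generated from 2 with one equivalent of ethylmagnesium bromide, to give bromomagnesium (S)-20-methyldocosan-1-olate F5 and, after acidic work-up, 9, which enters step 3 unchanged.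

**Step 3.** Once the carboxylic acid is depleted, O-alkylation of the phenols can set in, and the catechol may trap the phosphonium species as a cyclic phosphorane. The C23 alcohol is also poorly soluble in cold THF, which slows activation.
Fallback (sets out from 9, returns at 12): acyl activation with the catechol masked. Alcohol 9 is esterified with 2,3-bis(benzyloxy)benzoic acid F6 (EDC·HCl, DMAP, CH2Cl2; Steglich esterification) to give (S)-20-methyldocosyl 2,3-bis(benzyloxy)benzoate F7, and hydrogenolysis (H2, Pd/C, EtOAc) removes both benzyl groups to give 12.

**Step 1.** Wurtz-type homocoupling during Grignard formation and at copper consumes the nucleophile. Sluggish coupling of the aggregated magnesium alkoxide allows reduction or elimination of the bromide to compete.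
Fallback (sets out from 1, returns at 6): the same C10–C11 bond is made without organomagnesium, by B-alkyl Suzuki–Miyaura coupling. Dec-9-en-1-ol F8 is silylated (TBSCl, imidazole, DMF) to tert-butyl(dec-9-en-1-yloxy)dimethylsilane F9 and hydroborated with 9-BBN to 9-[10-(tert-butyldimethylsilyloxy)decyl]-9-borabicyclo[3.3.1]nonane F10. This is coupled with 1 (Pd(OAc)2, PCy3, K3PO4·H2O, THF, rt) to give tert-butyl(henicos-20-en-1-yloxy)dimethylsilane F11, and TBAF in THF gives 6.

## Further compounds

F1 | step 2 | (S)-2-methylbutylmagnesium bromide | CC[C@H](C)C[Mg]Br
F2 | step 2 | 1,8-dibromooctane | BrCCCCCCCCBr
F3 | step 2 | (S)-1-bromo-10-methyldodecane | CC[C@H](C)CCCCCCCCCBr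
F4 | step 2 | (S)-10-methyldodecylmagnesium bromide | CC[C@H](C)CCCCCCCCC[Mg]Br
F5 | step 2 | bromomagnesium (S)-20-methyldocosan-1-olate | CC[C@H](C)CCCCCCCCCCCCCCCCCCCO[Mg]Br
F6 | step 3 | 2,3-bis(benzyloxy)benzoic acid | OC(=O)c1cccc(OCc2ccccc2)c1OCc1ccccc1
F7 | step 3 | (S)-20-methyldocosyl 2,3-bis(benzyloxy)benzoate | CC[C@H](C)CCCCCCCCCCCCCCCCCCCOC(=O)c1cccc(OCc2ccccc2)c1OCc1ccccc1
F8 | step 1 | dec-9-en-1-ol | C=CCCCCCCCCO
F9 | step 1 | tert-butyl(dec-9-en-1-yloxy)dimethylsilane | C=CCCCCCCCCO[Si](C)(C)C(C)(C)C
F10 | step 1 | 9-[10-(tert-butyldimethylsilyloxy)decyl]-9-borabicyclo[3.3.1]nonane | CC(C)(C)[Si](C)(C)OCCCCCCCCCCB1C2CCCC1CCC2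
F11 | step 1 | tert-butyl(henicos-20-en-1-yloxy)dimethylsilane | C=CCCCCCCCCCCCCCCCCCCCO[Si](C)(C)C(C)(C)C
A1 | alternative 1 | (S)-1-bromo-2-methylbutane | CC[C@H](C)CBr
A2 | alternative 1 | 18-bromooctadecan-1-ol | OCCCCCCCCCCCCCCCCCCBr
A3 | alternative 2 | (E)-1-bromobut-2-ene | C/C=C/CBr
A4 | alternative 2 | [18-(tert-butyldimethylsilyloxy)octadecyl]magnesium bromide | CC(C)(C)[Si](C)(C)OCCCCCCCCCCCCCCCCCC[Mg]Br
A5 | alternative 2 | (R)-20-methyldocos-21-en-1-ol | C=C[C@H](C)CCCCCCCCCCCCCCCCCCCO
A6 | alternative 3 | 20-methylidenedocosan-1-ol | C=C(CC)CCCCCCCCCCCCCCCCCCCO
A7 | alternative 3 | (E)-20-methyldocos-20-en-1-ol | C/C=C(\C)CCCCCCCCCCCCCCCCCCCO
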